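**Retrosynthetic overview**
1. Feature: the central benzene ring is hexasubstituted. It carries oxygen on C3 (OH) and C5 (OMe), meta to each other, and carbon on C1 (2-arylethyl) and on C2, C4 and C6 (4-hydroxybenzyl). This is the pattern of a folded, C-alkylated 1,3,5-triketone, so all six substituents can be set in an open chain.
2. Endgame: the target comes from one hydrogenation (stilbene C=C and three O-benzyl groups), preceded by mono-O-methylation of a C2v-symmetric 2,4,6-tribenzyl-5-styrylresorcinol whose two OH groups are equivalent.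
3. Key disconnection: ring bond C1–C6 is opened to a non-1-ene-3,5,7-trione. In the forward sense the C8 methylene adds to the cinnamoyl carbonyl C3 and the aldol aromatises. This is the only ring made; the four outer arenes are bought.
4. The triketone comes from terminal acylation of a 2-benzylated β-diketone dianion with the Weinreb amide of 3-methoxycinnamic acid. The diketone comes from acetylacetone and three molecules of 4-(benzyloxy)benzyl chloride (two terminal, one central alkylation). The phenols therefore arrive already benzylated, and no O-benzylation is run beside an acidic diketone CH2.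

Key step: step 5

Remark: the target has no stereocentre, stereogenic axis or C=C bond and is achiral, so no enantiocontrol is needed; 4-(benzyloxy)benzyl chloride is taken as a catalogue compound.

**Step 1**
Reactants: 1 pentane-2,4-dione; 2 4-(benzyloxy)benzyl chloride (2 equiv in two portions)
Product: 4 1,7-bis[4-(benzyloxy)phenyl]heptane-3,5-dione, via mono-alkylated diketone enolate 3 (not isolated)
Conditions: LDA (2.1 equiv), THF, −78 → 0 °C; 2 (1.0 equiv), 0 °C; LDA (1.05 equiv), 0 °C; 2 (1.0 equiv), 0 °C → rt; aq NH4Cl
Reagents that add atoms: none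
Why: This is an iterated γ-alkylation of a β-diketone 1,3-dianion, in which the terminal carbanion is by far the most nucleophilic site and the enolate of 3 is deprotonated again at its free CH3 (more acidic and less hindered than the new CH2), so both arms should end at the chain termini and no stereocentre forms.

**Step 2**
Reactants: 4 1,7-bis[4-(benzyloxy)phenyl]heptane-3,5-dione; 2 4-(benzyloxy)benzyl chloride (1.0 equiv)
Product: 5 4-[4-(benzyloxy)benzyl]-1,7-bis[4-(benzyloxy)phenyl]heptane-3,5-dione
Conditions: K2CO3 (1.2 equiv), NaI (cat.), acetone, reflux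
Reagents that add atoms: none
Why: This is a C-alkylation of the β-diketone mono-enolate with a soft benzylic halide under Finkelstein catalysis, where one equivalent of halide limits double alkylation, the aprotic medium avoids the retro-Claisen cleavage that alcoholic carbonate causes in 2-alkyl-1,3-diketones, and the new CH is stereolabile.

**Step 3**
Reactants: 6 (E)-3-(3-methoxyphenyl)prop-2-enoic acid (3-methoxycinnamic acid)
Product: 8 (E)-N-methoxy-3-(3-methoxyphenyl)-N-methylprop-2-enamide, via acyl imidazolide 7 (not isolated)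
Conditions: CDI (1.1 equiv), CH2Cl2, rt; MeNH(OMe)·HCl (1.2 equiv), rt
Reagents that add atoms: N,O-dimethylhydroxylamine hydrochloride CNOC.Cl; 1,1'-carbonyldiimidazole O=C(n1ccnc1)n1ccnc1 (imidazolyl group of 7 only)
Why: Acyl imidazolide activation followed by aminolysis (Weinreb amide synthesis) is mild and leaves the E-alkene and the aryl methyl ether untouched.

**Step 4**
Reactants: 5 4-[4-(benzyloxy)benzyl]-1,7-bis[4-(benzyloxy)phenyl]heptane-3,5-dione; 8 (E)-N-methoxy-3-(3-methoxyphenyl)-N-methylprop-2-enamide
Product: 10 (E)-4,6-bis[4-(benzyloxy)benzyl]-9-[4-(benzyloxy)phenyl]-1-(3-methoxyphenyl)non-1-ene-3,5,7-trione, via tetrahedral lithium adduct 9 (not isolated)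
Conditions: LDA (2.2 equiv), THF, −78 → 0 °C; 8 (1.0 equiv), −78 → 0 °C; cold aq NH4Cl
Reagents that add atoms: none
Why: This is a Weinreb ketone synthesis with a β-diketone 1,3-dianion, in which the two α'-CH2 groups of 5 are equivalent, the hard lithium carbanion adds 1,2 to the poorly Michael-accepting unsaturated amide, and the chelated adduct 9 survives until the quench, so the more acidic triketone neither quenches unreacted dianion nor is attacked twice; C4 and C6 are stereolabile and are erased in step 5.

**Step 5**
Reactants: 10 (E)-4,6-bis[4-(benzyloxy)benzyl]-9-[4-(benzyloxy)phenyl]-1-(3-methoxyphenyl)non-1-ene-3,5,7-trione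
Product: 12 2,4,6-tris[4-(benzyloxy)benzyl]-5-[(E)-2-(3-methoxyphenyl)ethenyl]benzene-1,3-diol, via cyclic aldol 11 (not isolated)
Conditions: DBU (1.0 equiv), 4 Å MS, degassed PhMe, 110 °C, Ar; then 1 M HCl
Reagents that add atoms: none
Why: DBU deprotonates the chain reversibly, and the small equilibrium share of the C7/C8 enolate (chain numbering of 10) adds through C8 to the still ketonic cinnamoyl carbonyl C3 to give aldol 11, which loses water by E1cB (acidic H at C4 and C8) and tautomerises twice to resorcinol 12, so that C3–C8 becomes bond C1–C6 of the central ring. The closest known reaction types are the alkali-induced aldol cyclodehydration of heptane-2,4,6-trione to orcinol and the aldol closure of styryl-terminated polyketo acids onto their cinnamoyl carbonyl, the laboratory counterparts of the stilbene-synthase fold. The ring closes in the favoured 6-(enolendo)-exo-trig mode, since the enolate bond C7=C8 lies inside the new ring and the C3=O bond outside it, and the stereocentres of 11 are transient, so none remains in 12. Regiochemistry is fixed by the substrate, because C2 is vinylic and cannot form an enolate and every other carbanion/carbonyl pairing (C4→C7, C6→C3, C8→C5) would give a four-membered ring, leaving C8→C3 as the only closure that can aromatise. The aldol must beat O-cyclisation (O3 onto C7, towards a 4-pyranone), 6-endo conjugate addition of O5 or C6 to the styryl β-carbon C1, and retro-Claisen cleavage: the benzyl groups at C4 and C6 keep the dicarbonyl units largely in the keto form so that C3 stays electrophilic, attack by C6 would build a quaternary centre beside a benzylic methine, the conjugate additions should be reversible under an amidine base at reflux whereas aromatisation is not, and dehydration of the O-cyclised hemiketal is acid-driven. A non-nucleophilic base with sieves is chosen because hydroxide and alkoxide cleave 2-alkyl-1,3-diketones, and a non-coordinating cation is chosen because a metal chelated between O5 and O7 would hold C4 and C8 apart in the extended W form, while closure needs both oxygens turned outward.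

**Step 6**
Reactants: 12 2,4,6-tris[4-(benzyloxy)benzyl]-5-[(E)-2-(3-methoxyphenyl)ethenyl]benzene-1,3-diol
Product: 13 2,4,6-tris[4-(benzyloxy)benzyl]-3-methoxy-5-[(E)-2-(3-methoxyphenyl)ethenyl]phenol
Conditions: K2CO3 (1.0 equiv), MeI (1.0 equiv), DMF, 0 °C → rt; unreacted 12 recycled
Reagents that add atoms: iodomethane CI
Why: In this Williamson O-methylation the two phenols are symmetry-equivalent, so either gives the same 13, while one equivalent each of base and MeI limits the second methylation and the polar aprotic medium favours O- over C-alkylation of the fully substituted ring.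

**Step 7**
Reactants: 13 2,4,6-tris[4-(benzyloxy)benzyl]-3-methoxy-5-[(E)-2-(3-methoxyphenyl)ethenyl]phenol
Product: 14 2,4,6-tris(4-hydroxybenzyl)-3-methoxy-5-[2-(3-methoxyphenyl)ethyl]phenol (target)
Conditions: H2 (1–3 bar), 10% Pd/C, EtOAc/MeOH, rt
Reagents that add atoms: none
Why: Heterogeneous catalytic hydrogenation should saturate the stilbene C=C and hydrogenolyse the three aryl benzyl ethers in one operation, while aryl methyl ethers and diarylmethane C–C bonds are inert under these conditions.

**Compound list**
1 | pentane-2,4-dione | CC(=O)CC(C)=O | starting material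
2 | 4-(benzyloxy)benzyl chloride | ClCc1ccc(OCc2ccccc2)cc1 | starting material
3 | 6-[4-(benzyloxy)phenyl]hexane-2,4-dione (present as its lithium enolate, drawn neutral) | CC(=O)CC(=O)CCc1ccc(OCc2ccccc2)cc1 | intermediate
4 | 1,7-bis[4-(benzyloxy)phenyl]heptane-3,5-dione | O=C(CCc1ccc(OCc2ccccc2)cc1)CC(=O)CCc1ccc(OCc2ccccc2)cc1 | intermediate
5 | 4-[4-(benzyloxy)benzyl]-1,7-bis[4-(benzyloxy)phenyl]heptane-3,5-dione | O=C(CCc1ccc(OCc2ccccc2)cc1)C(Cc1ccc(OCc2ccccc2)cc1)C(=O)CCc1ccc(OCc2ccccc2)cc1 | intermediate
6 | (E)-3-(3-methoxyphenyl)prop-2-enoic acid | COc1cccc(/C=C/C(=O)O)c1 | starting material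
7 | (E)-1-(imidazol-1-yl)-3-(3-methoxyphenyl)prop-2-en-1-one | COc1cccc(/C=C/C(=O)n2ccnc2)c1 | intermediate
8 | (E)-N-methoxy-3-(3-methoxyphenyl)-N-methylprop-2-enamide | COc1cccc(/C=C/C(=O)N(C)OC)c1 | intermediate
9 | tetrahedral adduct of the dianion of 5 with 8 (lithium alkoxide/enolate in the flask, drawn neutral; stereolabile mixture) | COc1cccc(/C=C/C(O)(N(C)OC)C(Cc2ccc(OCc3ccccc3)cc2)C(=O)C(Cc2ccc(OCc3ccccc3)cc2)C(=O)CCc2ccc(OCc3ccccc3)cc2)c1 | intermediate
10 | (E)-4,6-bis[4-(benzyloxy)benzyl]-9-[4-(benzyloxy)phenyl]-1-(3-methoxyphenyl)non-1-ene-3,5,7-trione (stereolabile keto/enol mixture) | COc1cccc(/C=C/C(=O)C(Cc2ccc(OCc3ccccc3)cc2)C(=O)C(Cc2ccc(OCc3ccccc3)cc2)C(=O)CCc2ccc(OCc3ccccc3)cc2)c1 | intermediate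
11 | 2,4,6-tris[4-(benzyloxy)benzyl]-5-hydroxy-5-[(E)-2-(3-methoxyphenyl)ethenyl]cyclohexane-1,3-dione (transient diastereomer mixture) | COc1cccc(/C=C/C2(O)C(Cc3ccc(OCc4ccccc4)cc3)C(=O)C(Cc3ccc(OCc4ccccc4)cc3)C(=O)C2Cc2ccc(OCc3ccccc3)cc2)c1 | intermediate
12 | 2,4,6-tris[4-(benzyloxy)benzyl]-5-[(E)-2-(3-methoxyphenyl)ethenyl]benzene-1,3-diol | COc1cccc(/C=C/c2c(Cc3ccc(OCc4ccccc4)cc3)c(O)c(Cc3ccc(OCc4ccccc4)cc3)c(O)c2Cc2ccc(OCc3ccccc3)cc2)c1 | intermediate
13 | 2,4,6-tris[4-(benzyloxy)benzyl]-3-methoxy-5-[(E)-2-(3-methoxyphenyl)ethenyl]phenol | COc1cccc(/C=C/c2c(Cc3ccc(OCc4ccccc4)cc3)c(O)c(Cc3ccc(OCc4ccccc4)cc3)c(OC)c2Cc2ccc(OCc3ccccc3)cc2)c1 | intermediate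
14 | 2,4,6-tris(4-hydroxybenzyl)-3-methoxy-5-[2-(3-methoxyphenyl)ethyl]phenol (achiral) | COc1cccc(CCc2c(Cc3ccc(O)cc3)c(O)c(Cc3ccc(O)cc3)c(OC)c2Cc2ccc(O)cc2)c1 | target

**Total step count:** 7. **Longest linear sequence:** 6 (steps 1, 2, 4, 5, 6, 7 from pentane-2,4-dione).

**Steps most likely to fail**

Step 5 (key step). The C8 enolate is only a minor equilibrium species. The chain may therefore be diverted into conjugate addition at the styryl β-carbon, into O-cyclisation, or into retro-Claisen fragmentation before the aldol occurs.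
- The fallback sets out from 2 and comes back at 12. The ring is bought instead of built.
- Heck coupling of commercial 5-bromobenzene-1,3-diol with commercial 3-vinylanisole (Pd(OAc)2, P(o-tol)3, Et3N, DMF, 100 °C) should give (E)-5-[2-(3-methoxyphenyl)ethenyl]benzene-1,3-diol F1.
- Positions C2, C4 and C6 of F1 are each ortho or para to both hydroxyl groups, so they are far more nucleophilic than any other ring present.
- A threefold Friedel–Crafts benzylation with 2 (3.3 equiv, cat. ZnCl2, CH2Cl2/HFIP, 0 °C → rt) should therefore fill all three positions and deliver 12.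

Step 4. The hindered secondary carbanion may add slowly or incompletely. The strong base may also fragment the N-methoxy amide with loss of formaldehyde, or conjugate addition may compete.
- The fallback sets out from 5 and 8 and comes back at 10. It replaces acylation by aldol addition and oxidation.
- DIBAL-H (THF, −78 °C) should reduce 8 to (E)-3-(3-methoxyphenyl)prop-2-enal F2.
- The dianion of 5 (LDA, 2.2 equiv, THF, −78 °C) should add 1,2 to this much more reactive electrophile. The product is (E)-4,6-bis[4-(benzyloxy)benzyl]-9-[4-(benzyloxy)phenyl]-3-hydroxy-1-(3-methoxyphenyl)non-1-ene-5,7-dione F3, a diastereomer mixture that is kept neutral to avoid lactol dehydration.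
- Activated MnO2 in CH2Cl2 should oxidise the allylic alcohol of F3 selectively to 10.

Step 6. Discrimination between the first and second methylation may be poor, and over-methylated material is lost irreversibly. Some C-methylation with dearomatisation may also occur.
- The fallback sets out from 12 and comes back at 13. It replaces an irreversible statistical step by a reversible one.
- TBSOTf (1.0 equiv, 2,6-lutidine, CH2Cl2, −78 °C) should give 2,4,6-tris[4-(benzyloxy)benzyl]-3-[(tert-butyldimethylsilyl)oxy]-5-[(E)-2-(3-methoxyphenyl)ethenyl]phenol F4. Over-silylation can be undone with fluoride, which returns material to 12.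
- Exhaustive methylation (NaH, excess MeI, THF, 0 °C → rt) needs no selectivity. It should give tert-butyl{2,4,6-tris[4-(benzyloxy)benzyl]-3-methoxy-5-[(E)-2-(3-methoxyphenyl)ethenyl]phenoxy}dimethylsilane F5.
- TBAF (THF, 0 °C) then releases 13.

**Further compounds**
F1 | step 5 | (E)-5-[2-(3-methoxyphenyl)ethenyl]benzene-1,3-diol | COc1cccc(/C=C/c2cc(O)cc(O)c2)c1
F2 | step 4 | (E)-3-(3-methoxyphenyl)prop-2-enal | COc1cccc(/C=C/C=O)c1
F3 | step 4 | (E)-4,6-bis[4-(benzyloxy)benzyl]-9-[4-(benzyloxy)phenyl]-3-hydroxy-1-(3-methoxyphenyl)non-1-ene-5,7-dione | COc1cccc(/C=C/C(O)C(Cc2ccc(OCc3ccccc3)cc2)C(=O)C(Cc2ccc(OCc3ccccc3)cc2)C(=O)CCc2ccc(OCc3ccccc3)cc2)c1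
F4 | step 6 | 2,4,6-tris[4-(benzyloxy)benzyl]-3-[(tert-butyldimethylsilyl)oxy]-5-[(E)-2-(3-methoxyphenyl)ethenyl]phenol | COc1cccc(/C=C/c2c(Cc3ccc(OCc4ccccc4)cc3)c(O)c(Cc3ccc(OCc4ccccc4)cc3)c(O[Si](C)(C)C(C)(C)C)c2Cc2ccc(OCc3ccccc3)cc2)c1
F5 | step 6 | tert-butyl{2,4,6-tris[4-(benzyloxy)benzyl]-3-methoxy-5-[(E)-2-(3-methoxyphenyl)ethenyl]phenoxy}dimethylsilane | COc1cccc(/C=C/c2c(Cc3ccc(OCc4ccccc4)cc3)c(OC)c(Cc3ccc(OCc4ccccc4)cc3)c(O[Si](C)(C)C(C)(C)C)c2Cc2ccc(OCc3ccccc3)cc2)c1
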